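**Plan**

1. Numbering: heavy atoms 1–35 as in the target SMILES; ring A = oxepane O16/C17/C7/C9/C10/C11/C13, ring B = C6/C7/C17/C18/C19/C20, ring C = enone ring C2/C3/C23/C24/C25/C26, ring D = C23/C24/C28/C31/C32/C33.
2. Cuts: first C3–C4 (C4 alkyllithium onto the C3 carbonyl of a ring CD enone, then oxidative 1,3-transposition). Then, in ring A, the segment O16–C13(Me2)–C11(=O) is read as a 2,2-dimethylfuran-3(2H)-one whose C10=C17 bond has the alkene carbons C9 and C7 inserted, so C10–C9 and C17–C7 are cut and C10–C17 is restored. Last, C20–C6 (allylboration of methyl levulinate).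
3. Forward, left half: C4–C9 allylboronate plus levulinate, then furanone 13, then rings B and A in one flask (photocycloaddition closes ring B, fragmentation–reduction expands the furanone to ring A), then C11 alcohol and C4 iodide.
4. Forward, right half: ring D is annulated onto an anisole (future ring C) as a tetralone; methyl addition, Birch reduction, directed hydrogenation and a carbonyl transposition give the ring CD enone. The halves are joined at C3–C4 and desilylated.
5. Stereochemistry: C20 and C6 from a diol-catalysed (Z)-allylboration through a chair transition state; C7 from the chair-like photocycloaddition; C17 from axial hydride delivery; C11 from oxazaborolidine reduction; C28 from a catalytic asymmetric methyl addition; C23 and C24 from hydrogenation directed by the C28 hydroxyl.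

Key step: step 7

Assumption: the absolute sense of the two catalyst-controlled additions (steps 3 and 13) is taken as drawn; if either catalyst delivers the opposite face, its mirror-image form is used and nothing else changes.

Remark: C4 is carried as a benzyl ether so that it can be unmasked by hydrogenolysis beside three silyl ethers. Epimer mixtures at C2 (28), at the epoxide of 30 and at the carbinol carbon of 31 and 35 are inconsequential, because these centres become trigonal later.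

**Route**

Step 1
Reactants: 1 3-(benzyloxy)propanal
Product: 2 {[(3Z)-4-iodopent-3-en-1-yl]oxy}methylbenzene
Conditions: EtPPh3I, n-BuLi, THF, 0 °C; I2, −78 °C; NaN(SiMe3)2, −20 °C; then 1, −78 °C → rt
Reagents that add atoms: ethyltriphenylphosphonium iodide, CC[P+](c1ccccc1)(c1ccccc1)c1ccccc1.[I-]; iodine, II
Why: Stork–Zhao olefination with the iodo-ylide Ph3P=C(I)CH3 passes through the kinetically favoured cis-oxaphosphetane and should give the (Z)-iodoalkene (iodine cis to the chain), which fixes the later boronate geometry.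

Step 2
Reactants: 2 {[(3Z)-4-iodopent-3-en-1-yl]oxy}methylbenzene
Product: 4 diisopropyl [(2Z)-5-(benzyloxy)-2-methylpent-2-en-1-yl]boronate, via alkenyllithium 3 (not isolated)
Conditions: t-BuLi (2 equiv), Et2O, −78 °C; BrCH2B(O-i-Pr)2, −78 °C → rt
Reagents that add atoms: diisopropyl (bromomethyl)boronate, CC(C)OB(CBr)OC(C)C
Why: Iodine–lithium exchange retains the alkene geometry, and the boron ate complex rearranges by 1,2-shift with loss of bromide (Matteson homologation), so the chain stays cis to the new CH2B group.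

Step 3
Reactants: 4 diisopropyl [(2Z)-5-(benzyloxy)-2-methylpent-2-en-1-yl]boronate; 5 methyl levulinate
Product: 7 (5S)-5-[(3S)-5-(benzyloxy)-2-methylpent-1-en-3-yl]-5-methyldihydrofuran-2(3H)-one, via hydroxy ester 6 (not isolated)
Conditions: (R)-3,3'-dibromo-1,1'-bi-2-naphthol (15 mol%), PhCF3/toluene, −35 °C; aq. work-up; TsOH (cat.), CH2Cl2, rt
Reagents that add atoms: none
Why: Diol-catalysed allylboration of a methyl ketone through a closed chair (Zimmerman–Traxler) transition state: with the ester arm equatorial and the ketone methyl axial, the (Z)-boronate carries its γ-substituent axial and should give the (4S,5S) pair (C20, C6), the chiral diol choosing the ketone face; acid then closes the γ-lactone.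

Step 4
Reactants: 7 (5S)-5-[(3S)-5-(benzyloxy)-2-methylpent-1-en-3-yl]-5-methyldihydrofuran-2(3H)-one
Product: 8 (4S,5S)-7-(benzyloxy)-4-hydroxy-N-methoxy-N,4-dimethyl-5-(prop-1-en-2-yl)heptanamide
Conditions: MeNH(OMe)·HCl, i-PrMgCl, THF, −20 → 0 °C
Reagents that add atoms: N,O-dimethylhydroxylamine hydrochloride, CNOC.Cl
Why: Aminolysis of the lactone by the magnesium amide opens the ring to the N-methoxy-N-methylamide and frees the tertiary alcohol for protection.

Step 5
Reactants: 8 (4S,5S)-7-(benzyloxy)-4-hydroxy-N-methoxy-N,4-dimethyl-5-(prop-1-en-2-yl)heptanamide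
Product: 9 (4S,5S)-7-(benzyloxy)-N-methoxy-N,4-dimethyl-5-(prop-1-en-2-yl)-4-[(triethylsilyl)oxy]heptanamide
Conditions: Et3SiOTf, 2,6-lutidine, CH2Cl2, −78 → 0 °C
Reagents that add atoms: triethylsilyl trifluoromethanesulfonate, CC[Si](CC)(CC)OS(=O)(=O)C(F)(F)F
Why: Silyl triflate silylation of the hindered tertiary alcohol; the ether keeps this oxygen from adding to the furanone (oxa-Michael, spiroketal) and to the later oxocarbenium ion.

Step 6
Reactants: 9 (4S,5S)-7-(benzyloxy)-N-methoxy-N,4-dimethyl-5-(prop-1-en-2-yl)-4-[(triethylsilyl)oxy]heptanamide; 10 3-hydroxy-3-methylbutan-2-one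
Product: 13 5-{(3S,4S)-6-(benzyloxy)-3-methyl-4-(prop-1-en-2-yl)-3-[(triethylsilyl)oxy]hexyl}-2,2-dimethylfuran-3(2H)-one, via dilithium dianion 11 (not isolated), via hydroxy diketone 12 (not isolated)
Conditions: 10, LiN(i-Pr)2 (2.2 equiv), THF, −78 → −20 °C; 9, −78 → 0 °C; aq. NH4Cl; PPTS (cat.), CH2Cl2, 4 Å MS, rt
Reagents that add atoms: none
Why: Claisen-type C-acylation of the ketone enolate by the N-methoxy-N-methylamide (the chelated tetrahedral intermediate stops over-addition), then acid-catalysed cyclodehydration of the 1-hydroxy-2,4-dione to the furan-3(2H)-one.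

Step 7
Reactants: 13 5-{(3S,4S)-6-(benzyloxy)-3-methyl-4-(prop-1-en-2-yl)-3-[(triethylsilyl)oxy]hexyl}-2,2-dimethylfuran-3(2H)-one
Product: 16 (5aS,6S,7S,9aS)-6-[2-(benzyloxy)ethyl]-2,2,5a,7-tetramethyl-7-[(triethylsilyl)oxy]octahydro-1-benzoxepin-3(2H)-one, via cyclobutane photoadduct 14 (not isolated), via trimethylsilyl enol ether 15 (not isolated)
Conditions: hν (350 nm, Pyrex), degassed CH2Cl2, 0 °C; then Et3SiH, Me3SiOTf, −78 → −20 °C; aq. NaHCO3; K2CO3, MeOH, 0 °C
Reagents that add atoms: none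
Why: Proposed new method: excitation gives the furanone triplet, whose β-carbon C17 attacks the internal alkene carbon C7 (ring B), and the 1,4-biradical collapses by C10–C9 bonding to cyclobutane 14; silyl triflate then activates the C11 ketone so that the lone pair of O16 expels C10 as its silyl enol ether (a retro-Mukaiyama-aldol opening of a donor–acceptor cyclobutane, driven by strain release), and Et3SiH reduces the seven-membered oxocarbenium ion at C17. The closest known reactions are the intramolecular enone–alkene [2+2] photocycloaddition, intermolecular photocycloadditions of furan-3(2H)-ones, the de Mayo fragmentation, and Lewis-acid opening of alkoxy-substituted donor–acceptor cyclobutanes with silane reduction of cyclic oxocarbenium ions. Ring B closes by the first C17–C7 bond (6-exo-trig through a chair-like tether), the cyclobutane by biradical recombination, and ring A is not closed by a new bond but arises when cleavage of the shared C10–C17 bond merges cyclobutane and furanone into the oxepane (two-carbon ring expansion). C7 is set in the photocycloaddition: with the C6 side chain equatorial and H6 eclipsing the C7=C9 bond (least allylic strain), C9 should end up trans to the C5 chain and methyl C8 axial; C17 is set by axial hydride attack anti to the axial methyl C8, which gives the trans ring fusion. The step needs straight rather than crossed regiochemistry, which the four-atom tether secures; the correct alkene face, which rests on the C6 stereocentre and is the untested point; and cleavage of C10–C17 only, which the push–pull substitution (O16 on C17, carbonyl next to C10) secures, the ketone being masked as its enol ether while the silane is present.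

Step 8
Reactants: 16 (5aS,6S,7S,9aS)-6-[2-(benzyloxy)ethyl]-2,2,5a,7-tetramethyl-7-[(triethylsilyl)oxy]octahydro-1-benzoxepin-3(2H)-one
Product: 17 (3S,5aS,6S,7S,9aS)-6-[2-(benzyloxy)ethyl]-2,2,5a,7-tetramethyl-7-[(triethylsilyl)oxy]decahydro-1-benzoxepin-3-ol
Conditions: (R)-2-methyl-CBS-oxazaborolidine, BH3·SMe2, THF, −20 °C; MeOH
Reagents that add atoms: none
Why: Corey–Bakshi–Shibata reduction, in which the quaternary C13 acts as the large and the C10 methylene as the small ketone substituent, so the (R)-catalyst should deliver hydride to the face that gives the (S)-alcohol at C11.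

Step 9
Reactants: 17 (3S,5aS,6S,7S,9aS)-6-[2-(benzyloxy)ethyl]-2,2,5a,7-tetramethyl-7-[(triethylsilyl)oxy]decahydro-1-benzoxepin-3-ol
Product: 18 (3S,5aS,6S,7S,9aS)-6-[2-(benzyloxy)ethyl]-3-[(tert-butyldimethylsilyl)oxy]-2,2,5a,7-tetramethyl-7-[(triethylsilyl)oxy]decahydro-1-benzoxepine
Conditions: t-BuMe2SiOTf, 2,6-lutidine, CH2Cl2, 0 °C
Reagents that add atoms: tert-butyldimethylsilyl trifluoromethanesulfonate, CC(C)(C)[Si](C)(C)OS(=O)(=O)C(F)(F)F
Why: Silyl triflate silylation of the hindered secondary alcohol gives an ether that survives the organolithium and the chromium oxidation to come.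

Step 10
Reactants: 18 (3S,5aS,6S,7S,9aS)-6-[2-(benzyloxy)ethyl]-3-[(tert-butyldimethylsilyl)oxy]-2,2,5a,7-tetramethyl-7-[(triethylsilyl)oxy]decahydro-1-benzoxepine
Product: 19 2-{(3S,5aS,6S,7S,9aS)-3-[(tert-butyldimethylsilyl)oxy]-2,2,5a,7-tetramethyl-7-[(triethylsilyl)oxy]decahydro-1-benzoxepin-6-yl}ethan-1-ol
Conditions: H2 (1 atm), Pd(OH)2/C, EtOAc, rt
Reagents that add atoms: none
Why: Catalytic hydrogenolysis of the benzyl ether; the saturated skeleton and the silyl ethers are inert under neutral conditions.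

Step 11
Reactants: 19 2-{(3S,5aS,6S,7S,9aS)-3-[(tert-butyldimethylsilyl)oxy]-2,2,5a,7-tetramethyl-7-[(triethylsilyl)oxy]decahydro-1-benzoxepin-6-yl}ethan-1-ol
Product: 20 (3S,5aS,6S,7S,9aS)-3-[(tert-butyldimethylsilyl)oxy]-6-(2-iodoethyl)-2,2,5a,7-tetramethyl-7-[(triethylsilyl)oxy]decahydro-1-benzoxepine
Conditions: I2, PPh3, imidazole, CH2Cl2, 0 °C → rt
Reagents that add atoms: iodine, II
Why: Appel-type iodination of the only free (primary) alcohol through its alkoxyphosphonium salt and SN2 displacement by iodide.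

Step 12
Reactants: 21 2-methylanisole; 22 5,5-dimethyldihydrofuran-2(3H)-one
Product: 24 7-methoxy-4,4,6-trimethyl-3,4-dihydronaphthalen-1(2H)-one, via arylpentanoic acid 23 (not isolated)
Conditions: AlCl3, CH2Cl2, 0 °C → rt; then P2O5/MeSO3H, 50 °C
Reagents that add atoms: none
Why: Friedel–Crafts alkylation by the tertiary cation from the lactone goes para to methoxy, and the intramolecular Friedel–Crafts acylation that follows can only use the unhindered ortho position of the new substituent, which places C33 on C23 and the future C28 on C24.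

Step 13
Reactants: 24 7-methoxy-4,4,6-trimethyl-3,4-dihydronaphthalen-1(2H)-one
Product: 25 (1S)-7-methoxy-1,4,4,6-tetramethyl-1,2,3,4-tetrahydronaphthalen-1-ol
Conditions: Me2Zn, Ti(O-i-Pr)4, trans-1,2-bis(hydroxycamphorsulfonamido)cyclohexane ligand (10 mol%), toluene/hexane, rt
Reagents that add atoms: dimethylzinc, C[Zn]C
Why: Titanium-mediated enantioselective addition of dimethylzinc to an aryl ketone under a chiral bis(sulfonamide) diol ligand sets C28, the one centre of the right half that is not relayed.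

Step 14
Reactants: 25 (1S)-7-methoxy-1,4,4,6-tetramethyl-1,2,3,4-tetrahydronaphthalen-1-ol
Product: 26 (1S)-7-methoxy-1,4,4,6-tetramethyl-1,2,3,4,5,8-hexahydronaphthalen-1-ol
Conditions: Li, NH3 (l), THF, t-BuOH, −78 °C; MeOH quench
Reagents that add atoms: none
Why: Birch reduction of the anisole ring protonates the two unsubstituted ring carbons (C3, C25) and leaves the methyl enol ether C26=C2 and the tetrasubstituted C23=C24 alkene; the benzylic oxygen travels as its lithium alkoxide, which resists C–O cleavage.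

Step 15
Reactants: 26 (1S)-7-methoxy-1,4,4,6-tetramethyl-1,2,3,4,5,8-hexahydronaphthalen-1-ol
Product: 28 (4aR,8S,8aS)-8-hydroxy-3,5,5,8-tetramethyloctahydronaphthalen-2(1H)-one, via saturated enol ether 27 (not isolated)
Conditions: [Ir(cod)(PCy3)(py)]PF6 (5 mol%), H2 (1 atm), CH2Cl2, rt; then 1 M HCl, THF, 0 °C
Reagents that add atoms: water, O
Why: Hydroxyl-directed hydrogenation: the cationic iridium catalyst binds the allylic tertiary hydroxyl and delivers both hydrogens to its own face of the tetrasubstituted alkene, which sets C23 and C24 cis to the C28 oxygen (cis ring fusion) before acid hydrolyses the remote enol ether.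

Step 16
Reactants: 28 (4aR,8S,8aS)-8-hydroxy-3,5,5,8-tetramethyloctahydronaphthalen-2(1H)-one
Product: 29 (4aR,8S,8aS)-8-hydroxy-3,5,5,8-tetramethyl-4a,5,6,7,8,8a-hexahydronaphthalen-2(1H)-one
Conditions: IBX (2-iodoxybenzoic acid), DMSO/toluene, 70 °C
Reagents that add atoms: none
Why: IBX dehydrogenation proceeds through the more substituted enol (towards C2) and should give the 2-methyl enone C2=C3, leaving the ring-fusion centres untouched.

Step 17
Reactants: 29 (4aR,8S,8aS)-8-hydroxy-3,5,5,8-tetramethyl-4a,5,6,7,8,8a-hexahydronaphthalen-2(1H)-one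
Product: 30 (4aR,8S,8aS)-3,4-epoxy-8-hydroxy-3,5,5,8-tetramethyloctahydronaphthalen-2(1H)-one
Conditions: H2O2 (30% aq.), NaOH, MeOH, 0 °C
Reagents that add atoms: hydrogen peroxide, OO
Why: Weitz–Scheffer nucleophilic epoxidation of the enone, the same reaction that converts carvone into its oxide.

Step 18
Reactants: 30 (4aR,8S,8aS)-3,4-epoxy-8-hydroxy-3,5,5,8-tetramethyloctahydronaphthalen-2(1H)-one
Product: 31 (4aS,5S,8aR)-2,5,8,8-tetramethyl-1,4,4a,5,6,7,8,8a-octahydronaphthalene-1,5-diol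
Conditions: N2H4·H2O, AcOH (cat.), MeOH, 0 °C → rt
Reagents that add atoms: none
Why: Wharton transposition: the epoxy hydrazone fragments with loss of nitrogen and moves the oxygen from C26 to C3 with the alkene now at C2=C26.

Step 19
Reactants: 31 (4aS,5S,8aR)-2,5,8,8-tetramethyl-1,4,4a,5,6,7,8,8a-octahydronaphthalene-1,5-diol
Product: 32 (4aS,5S,8aR)-5-hydroxy-2,5,8,8-tetramethyl-4a,5,6,7,8,8a-hexahydronaphthalen-1(4H)-one
Conditions: Dess–Martin periodinane, CH2Cl2, 0 °C → rt
Reagents that add atoms: none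
Why: Hypervalent-iodine oxidation of the secondary allylic alcohol to the enone; the tertiary alcohol cannot be oxidised.

Step 20
Reactants: 32 (4aS,5S,8aR)-5-hydroxy-2,5,8,8-tetramethyl-4a,5,6,7,8,8a-hexahydronaphthalen-1(4H)-one
Product: 33 (4aS,5S,8aR)-2,5,8,8-tetramethyl-5-[(triethylsilyl)oxy]-4a,5,6,7,8,8a-hexahydronaphthalen-1(4H)-one
Conditions: Et3SiOTf, 2,6-lutidine, CH2Cl2, −78 °C
Reagents that add atoms: triethylsilyl trifluoromethanesulfonate, CC[Si](CC)(CC)OS(=O)(=O)C(F)(F)F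
Why: Silyl triflate silylation of the tertiary alcohol at low temperature, so that the hydroxyl does not quench the alkyllithium of the next step.

Step 21
Reactants: 20 (3S,5aS,6S,7S,9aS)-3-[(tert-butyldimethylsilyl)oxy]-6-(2-iodoethyl)-2,2,5a,7-tetramethyl-7-[(triethylsilyl)oxy]decahydro-1-benzoxepine; 33 (4aS,5S,8aR)-2,5,8,8-tetramethyl-5-[(triethylsilyl)oxy]-4a,5,6,7,8,8a-hexahydronaphthalen-1(4H)-one
Product: 35 (4aS,5S,8aR)-1-{2-[(3S,5aS,6S,7S,9aS)-3-[(tert-butyldimethylsilyl)oxy]-2,2,5a,7-tetramethyl-7-[(triethylsilyl)oxy]decahydro-1-benzoxepin-6-yl]ethyl}-2,5,8,8-tetramethyl-5-[(triethylsilyl)oxy]-1,4,4a,5,6,7,8,8a-octahydronaphthalen-1-ol, via alkyllithium 34 (not isolated)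
Conditions: 20, t-BuLi (2.1 equiv), Et2O/pentane, −78 °C; then 33, THF, −78 °C; aq. NH4Cl
Reagents that add atoms: none
Why: Iodine–lithium exchange gives a primary alkyllithium that adds 1,2 to the enone carbonyl C3 (hard nucleophile, as in additions to carvone), forming the C3–C4 bond.

Step 22
Reactants: 35 (4aS,5S,8aR)-1-{2-[(3S,5aS,6S,7S,9aS)-3-[(tert-butyldimethylsilyl)oxy]-2,2,5a,7-tetramethyl-7-[(triethylsilyl)oxy]decahydro-1-benzoxepin-6-yl]ethyl}-2,5,8,8-tetramethyl-5-[(triethylsilyl)oxy]-1,4,4a,5,6,7,8,8a-octahydronaphthalen-1-ol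
Product: 36 (4aR,8S,8aS)-4-{2-[(3S,5aS,6S,7S,9aS)-3-[(tert-butyldimethylsilyl)oxy]-2,2,5a,7-tetramethyl-7-[(triethylsilyl)oxy]decahydro-1-benzoxepin-6-yl]ethyl}-3,5,5,8-tetramethyl-8-[(triethylsilyl)oxy]-4a,5,6,7,8,8a-hexahydronaphthalen-2(1H)-one
Conditions: pyridinium chlorochromate (C5H5NH[CrO3Cl]), 4 Å MS, CH2Cl2, rt
Reagents that add atoms: pyridinium chlorochromate, [O-][Cr](=O)(=O)Cl.c1cc[nH+]cc1
Why: Babler–Dauben oxidative transposition: the chromate ester of the tertiary allylic alcohol undergoes a [3,3]-shift and oxidation, which places the carbonyl at C26 and leaves the tetrasubstituted C2=C3 alkene bearing the side chain.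

Step 23
Reactants: 36 (4aR,8S,8aS)-4-{2-[(3S,5aS,6S,7S,9aS)-3-[(tert-butyldimethylsilyl)oxy]-2,2,5a,7-tetramethyl-7-[(triethylsilyl)oxy]decahydro-1-benzoxepin-6-yl]ethyl}-3,5,5,8-tetramethyl-8-[(triethylsilyl)oxy]-4a,5,6,7,8,8a-hexahydronaphthalen-2(1H)-one
Product: 37 target
Conditions: HF (48% aq.), MeCN, 0 °C → rt
Reagents that add atoms: none
Why: Acidic fluoride desilylation removes the three silyl ethers in one operation and should leave the enone, the oxepane and the tertiary alcohols unchanged.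

**Compound list**

1 | 3-(benzyloxy)propanal | O=CCCOCc1ccccc1 | starting material
2 | {[(3Z)-4-iodopent-3-en-1-yl]oxy}methylbenzene | C/C(I)=C/CCOCc1ccccc1 | intermediate
3 | [5-(benzyloxy)pent-2-en-2-yl]lithium, chain cis to lithium (geometry of 2 retained) | [Li]/C(C)=C\CCOCc1ccccc1 | intermediate
4 | diisopropyl [(2Z)-5-(benzyloxy)-2-methylpent-2-en-1-yl]boronate | CC(C)OB(OC(C)C)C/C(C)=C\CCOCc1ccccc1 | intermediate
5 | methyl levulinate (methyl 4-oxopentanoate) | COC(=O)CCC(C)=O | starting material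
6 | methyl (4S,5S)-7-(benzyloxy)-4-hydroxy-4-methyl-5-(prop-1-en-2-yl)heptanoate | COC(=O)CC[C@](C)(O)[C@@H](CCOCc1ccccc1)C(C)=C | intermediate
7 | (5S)-5-[(3S)-5-(benzyloxy)-2-methylpent-1-en-3-yl]-5-methyldihydrofuran-2(3H)-one | O=C1CC[C@](C)(O1)[C@@H](CCOCc2ccccc2)C(C)=C | intermediate
8 | (4S,5S)-7-(benzyloxy)-4-hydroxy-N-methoxy-N,4-dimethyl-5-(prop-1-en-2-yl)heptanamide | CON(C)C(=O)CC[C@](C)(O)[C@@H](CCOCc1ccccc1)C(C)=C | intermediate
9 | (4S,5S)-7-(benzyloxy)-N-methoxy-N,4-dimethyl-5-(prop-1-en-2-yl)-4-[(triethylsilyl)oxy]heptanamide | CON(C)C(=O)CC[C@](C)(O[Si](CC)(CC)CC)[C@@H](CCOCc1ccccc1)C(C)=C | intermediate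
10 | 3-hydroxy-3-methylbutan-2-one | CC(=O)C(C)(C)O | starting material
11 | dilithium 3-methylbut-1-ene-2,3-bis(olate) | [Li+].[Li+].[O-]C(=C)C(C)(C)[O-] | intermediate
12 | (8S,9S)-11-(benzyloxy)-2-hydroxy-2,8-dimethyl-9-(prop-1-en-2-yl)-8-[(triethylsilyl)oxy]undecane-3,5-dione | CC(C)(O)C(=O)CC(=O)CC[C@](C)(O[Si](CC)(CC)CC)[C@@H](CCOCc1ccccc1)C(C)=C | intermediate
13 | 5-{(3S,4S)-6-(benzyloxy)-3-methyl-4-(prop-1-en-2-yl)-3-[(triethylsilyl)oxy]hexyl}-2,2-dimethylfuran-3(2H)-one | CC1(C)OC(=CC1=O)CC[C@](C)(O[Si](CC)(CC)CC)[C@@H](CCOCc2ccccc2)C(C)=C | intermediate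
14 | 8-[2-(benzyloxy)ethyl]-3,3,7,9-tetramethyl-9-[(triethylsilyl)oxy]-2-oxatricyclo[5.4.0.0(1,5)]undecan-4-one; cyclobutane cis-fused to both rings, C9 trans to the C5 chain, configuration as in the SMILES | c1ccccc1COCC[C@H]2[C@]3(C)C[C@H]4C(=O)C(C)(C)O[C@@]34CC[C@]2(C)O[Si](CC)(CC)CC | intermediate
15 | (5aS,6S,7S,9aS)-6-[2-(benzyloxy)ethyl]-2,2,5a,7-tetramethyl-7-[(triethylsilyl)oxy]-3-[(trimethylsilyl)oxy]-2,5,5a,6,7,8,9,9a-octahydro-1-benzoxepine | c1ccccc1COCC[C@H]1[C@]2(C)CC=C(O[Si](C)(C)C)C(C)(C)O[C@H]2CC[C@]1(C)O[Si](CC)(CC)CC | intermediate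
16 | (5aS,6S,7S,9aS)-6-[2-(benzyloxy)ethyl]-2,2,5a,7-tetramethyl-7-[(triethylsilyl)oxy]octahydro-1-benzoxepin-3(2H)-one | c1ccccc1COCC[C@H]1[C@]2(C)CCC(=O)C(C)(C)O[C@H]2CC[C@]1(C)O[Si](CC)(CC)CC | intermediate
17 | (3S,5aS,6S,7S,9aS)-6-[2-(benzyloxy)ethyl]-2,2,5a,7-tetramethyl-7-[(triethylsilyl)oxy]decahydro-1-benzoxepin-3-ol | c1ccccc1COCC[C@H]1[C@]2(C)CC[C@H](O)C(C)(C)O[C@H]2CC[C@]1(C)O[Si](CC)(CC)CC | intermediate
18 | (3S,5aS,6S,7S,9aS)-6-[2-(benzyloxy)ethyl]-3-[(tert-butyldimethylsilyl)oxy]-2,2,5a,7-tetramethyl-7-[(triethylsilyl)oxy]decahydro-1-benzoxepine | c1ccccc1COCC[C@H]1[C@]2(C)CC[C@H](O[Si](C)(C)C(C)(C)C)C(C)(C)O[C@H]2CC[C@]1(C)O[Si](CC)(CC)CC | intermediate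
19 | 2-{(3S,5aS,6S,7S,9aS)-3-[(tert-butyldimethylsilyl)oxy]-2,2,5a,7-tetramethyl-7-[(triethylsilyl)oxy]decahydro-1-benzoxepin-6-yl}ethan-1-ol | OCC[C@H]1[C@]2(C)CC[C@H](O[Si](C)(C)C(C)(C)C)C(C)(C)O[C@H]2CC[C@]1(C)O[Si](CC)(CC)CC | intermediate
20 | (3S,5aS,6S,7S,9aS)-3-[(tert-butyldimethylsilyl)oxy]-6-(2-iodoethyl)-2,2,5a,7-tetramethyl-7-[(triethylsilyl)oxy]decahydro-1-benzoxepine | ICC[C@H]1[C@]2(C)CC[C@H](O[Si](C)(C)C(C)(C)C)C(C)(C)O[C@H]2CC[C@]1(C)O[Si](CC)(CC)CC | intermediate
21 | 2-methylanisole (1-methoxy-2-methylbenzene) | COc1ccccc1C | starting material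
22 | 5,5-dimethyldihydrofuran-2(3H)-one | CC1(C)CCC(=O)O1 | starting material
23 | 4-(4-methoxy-3-methylphenyl)-4-methylpentanoic acid | COc1ccc(cc1C)C(C)(C)CCC(O)=O | intermediate
24 | 7-methoxy-4,4,6-trimethyl-3,4-dihydronaphthalen-1(2H)-one | COc1cc2C(=O)CCC(C)(C)c2cc1C | intermediate
25 | (1S)-7-methoxy-1,4,4,6-tetramethyl-1,2,3,4-tetrahydronaphthalen-1-ol | COc1cc2c(cc1C)C(C)(C)CC[C@]2(C)O | intermediate
26 | (1S)-7-methoxy-1,4,4,6-tetramethyl-1,2,3,4,5,8-hexahydronaphthalen-1-ol | COC1=C(C)CC2=C(C1)[C@@](C)(O)CCC2(C)C | intermediate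
27 | (1S,4aR,8aS)-7-methoxy-1,4,4,6-tetramethyl-1,2,3,4,4a,5,8,8a-octahydronaphthalen-1-ol | COC1=C(C)C[C@@H]2[C@H](C1)[C@@](C)(O)CCC2(C)C | intermediate
28 | (4aR,8S,8aS)-8-hydroxy-3,5,5,8-tetramethyloctahydronaphthalen-2(1H)-one (both C3 epimers) | CC1C[C@@H]2[C@H](CC1=O)[C@@](C)(O)CCC2(C)C | intermediate
29 | (4aR,8S,8aS)-8-hydroxy-3,5,5,8-tetramethyl-4a,5,6,7,8,8a-hexahydronaphthalen-2(1H)-one | CC1=C[C@@H]2[C@H](CC1=O)[C@@](C)(O)CCC2(C)C | intermediate
30 | (4aR,8S,8aS)-3,4-epoxy-8-hydroxy-3,5,5,8-tetramethyloctahydronaphthalen-2(1H)-one (epoxide face not assigned) | CC12OC1[C@@H]1[C@H](CC2=O)[C@@](C)(O)CCC1(C)C | intermediate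
31 | (4aS,5S,8aR)-2,5,8,8-tetramethyl-1,4,4a,5,6,7,8,8a-octahydronaphthalene-1,5-diol (both C1 epimers) | CC1=CC[C@H]2[C@@H](C1O)C(C)(C)CC[C@]2(C)O | intermediate
32 | (4aS,5S,8aR)-5-hydroxy-2,5,8,8-tetramethyl-4a,5,6,7,8,8a-hexahydronaphthalen-1(4H)-one | CC1=CC[C@H]2[C@@H](C1=O)C(C)(C)CC[C@]2(C)O | intermediate
33 | (4aS,5S,8aR)-2,5,8,8-tetramethyl-5-[(triethylsilyl)oxy]-4a,5,6,7,8,8a-hexahydronaphthalen-1(4H)-one | CC1=CC[C@H]2[C@@H](C1=O)C(C)(C)CC[C@]2(C)O[Si](CC)(CC)CC | intermediate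
34 | (2-{(3S,5aS,6S,7S,9aS)-3-[(tert-butyldimethylsilyl)oxy]-2,2,5a,7-tetramethyl-7-[(triethylsilyl)oxy]decahydro-1-benzoxepin-6-yl}ethyl)lithium | [Li]CC[C@H]1[C@]2(C)CC[C@H](O[Si](C)(C)C(C)(C)C)C(C)(C)O[C@H]2CC[C@]1(C)O[Si](CC)(CC)CC | intermediate
35 | (4aS,5S,8aR)-1-{2-[(3S,5aS,6S,7S,9aS)-3-[(tert-butyldimethylsilyl)oxy]-2,2,5a,7-tetramethyl-7-[(triethylsilyl)oxy]decahydro-1-benzoxepin-6-yl]ethyl}-2,5,8,8-tetramethyl-5-[(triethylsilyl)oxy]-1,4,4a,5,6,7,8,8a-octahydronaphthalen-1-ol (both C1 epimers) | CC1=CC[C@H]2[C@@H](C1(O)CC[C@H]1[C@]3(C)CC[C@H](O[Si](C)(C)C(C)(C)C)C(C)(C)O[C@H]3CC[C@]1(C)O[Si](CC)(CC)CC)C(C)(C)CC[C@]2(C)O[Si](CC)(CC)CC | intermediate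
36 | (4aR,8S,8aS)-4-{2-[(3S,5aS,6S,7S,9aS)-3-[(tert-butyldimethylsilyl)oxy]-2,2,5a,7-tetramethyl-7-[(triethylsilyl)oxy]decahydro-1-benzoxepin-6-yl]ethyl}-3,5,5,8-tetramethyl-8-[(triethylsilyl)oxy]-4a,5,6,7,8,8a-hexahydronaphthalen-2(1H)-one | CC1=C(CC[C@H]2[C@]3(C)CC[C@H](O[Si](C)(C)C(C)(C)C)C(C)(C)O[C@H]3CC[C@]2(C)O[Si](CC)(CC)CC)[C@@H]2[C@H](CC1=O)[C@@](C)(O[Si](CC)(CC)CC)CCC2(C)C | intermediate
37 | (4aR,8S,8aS)-4-{2-[(3S,5aS,6S,7S,9aS)-3,7-dihydroxy-2,2,5a,7-tetramethyldecahydro-1-benzoxepin-6-yl]ethyl}-8-hydroxy-3,5,5,8-tetramethyl-4a,5,6,7,8,8a-hexahydronaphthalen-2(1H)-one | CC1=C(CC[C@H]2[C@]3(C)CC[C@H](O)C(C)(C)O[C@H]3CC[C@]2(C)O)[C@@H]2[C@H](CC1=O)[C@@](C)(O)CCC2(C)C | target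

**Step count and risks**

Total steps: 23. Longest linear sequence: 14 steps (steps 1–11, then 21–23); the right half (steps 12–20) is made in parallel.

Steps most likely to fail:

Step 7. The excited furanone may add to the wrong face of the isopropenyl group, or the Lewis-acid opening of the cyclobutane may stall and ionise the tertiary silyl ether instead. The fallback sets out from 9 and comes back at 16. Amide 9 is acylated with the lithium enolate of 3-methyl-3-[(trimethylsilyl)oxy]butan-2-one to give the silyloxy diketone F1. Irradiation of its enol (de Mayo reaction; the cyclobutanol opens by retro-aldol as it forms) gives the ring B cyclohexanone F2, in which C7 already carries methyl C8 and the C9–C10–C11 keto chain. Reductive etherification between the C13 silyl ether and the C17 ketone (Et3SiH with BiBr3 or Me3SiOTf) then closes the oxepane with axial hydride delivery and returns 16.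

Step 3. The trisubstituted allylboronate may scramble by 1,3-boron shift, or react through the chair with the ester arm axial, so that diastereo- and enantiocontrol are eroded. The fallback sets out from 1 and comes back at 7. Wittig reaction of 1 with Ph3P=C(CH3)CO2Et gives ethyl (2E)-5-(benzyloxy)-2-methylpent-2-enoate F3, and (i-Bu)2AlH reduces it to (2E)-5-(benzyloxy)-2-methylpent-2-en-1-ol F4. Sharpless epoxidation (Ti(O-i-Pr)4, L-(+)-diisopropyl tartrate, t-BuOOH) gives {(2S,3S)-3-[2-(benzyloxy)ethyl]-2-methyloxiran-2-yl}methanol F5. Isopropenylmagnesium bromide with CuI opens the epoxide at the secondary carbon with inversion to give (2R,3S)-3-[2-(benzyloxy)ethyl]-2,4-dimethylpent-4-ene-1,2-diol F6. Selective tosylation of the primary hydroxyl and K2CO3 give (2R)-2-[(3S)-5-(benzyloxy)-2-methylpent-1-en-3-yl]-2-methyloxirane F7. Diethyl malonate with NaOEt opens it at the CH2 carbon and closes the lactone ester F8, and Krapcho decarboxylation (LiCl, wet DMSO, heat) gives 7.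

Step 14. The dissolving metal may cleave the benzylic C–O bond before the ring is reduced. The fallback sets out from 25 and comes back at 28. NaSEt in DMF demethylates 25 to the phenol (8S)-3,5,5,8-tetramethyl-5,6,7,8-tetrahydronaphthalene-2,8-diol F9. Hydrogenation over Rh/Al2O3 adds hydrogen all-cis from the hydroxyl-bearing face to give (4aR,8S,8aS)-3,5,5,8-tetramethyldecahydronaphthalene-2,8-diol F10. Dess–Martin oxidation of the secondary alcohol gives 28.

**Further compounds**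

F1 | step 7 | (8S,9S)-11-(benzyloxy)-2,8-dimethyl-9-(prop-1-en-2-yl)-8-[(triethylsilyl)oxy]-2-[(trimethylsilyl)oxy]undecane-3,5-dione | CC(C)(O[Si](C)(C)C)C(=O)CC(=O)CC[C@](C)(O[Si](CC)(CC)CC)[C@@H](CCOCc1ccccc1)C(C)=C
F2 | step 7 | (2S,3S,4S)-3-[2-(benzyloxy)ethyl]-2,4-dimethyl-2-{4-methyl-3-oxo-4-[(trimethylsilyl)oxy]pentyl}-4-[(triethylsilyl)oxy]cyclohexan-1-one | CC(C)(O[Si](C)(C)C)C(=O)CC[C@@]1(C)[C@H](CCOCc2ccccc2)[C@@](C)(O[Si](CC)(CC)CC)CCC1=O
F3 | step 3 | ethyl (2E)-5-(benzyloxy)-2-methylpent-2-enoate | CCOC(=O)/C(C)=C/CCOCc1ccccc1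
F4 | step 3 | (2E)-5-(benzyloxy)-2-methylpent-2-en-1-ol | OC/C(C)=C/CCOCc1ccccc1
F5 | step 3 | {(2S,3S)-3-[2-(benzyloxy)ethyl]-2-methyloxiran-2-yl}methanol | OC[C@]1(C)O[C@H]1CCOCc2ccccc2
F6 | step 3 | (2R,3S)-3-[2-(benzyloxy)ethyl]-2,4-dimethylpent-4-ene-1,2-diol | OC[C@](C)(O)[C@@H](CCOCc1ccccc1)C(C)=C
F7 | step 3 | (2R)-2-[(3S)-5-(benzyloxy)-2-methylpent-1-en-3-yl]-2-methyloxirane | C[C@]1(CO1)[C@@H](CCOCc2ccccc2)C(C)=C
F8 | step 3 | ethyl (5S)-5-[(3S)-5-(benzyloxy)-2-methylpent-1-en-3-yl]-5-methyl-2-oxotetrahydrofuran-3-carboxylate (both C3 epimers) | CCOC(=O)C1C[C@](C)(OC1=O)[C@@H](CCOCc2ccccc2)C(C)=C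
F9 | step 14 | (8S)-3,5,5,8-tetramethyl-5,6,7,8-tetrahydronaphthalene-2,8-diol | Oc1cc2c(cc1C)C(C)(C)CC[C@]2(C)O
F10 | step 14 | (4aR,8S,8aS)-3,5,5,8-tetramethyldecahydronaphthalene-2,8-diol (epimers at C2 and C3) | CC1C[C@@H]2[C@H](CC1O)[C@@](C)(O)CCC2(C)C
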